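**Plan**

- Numbering: ring A is the trioxygenated ring (C1 carries the benzoyl carbon, OH on C2 and C6, ether O on C4), ring B is the phenyl ring, and the side chain is C1'–C8' counted from the OCH2. Ring A has oxygen on C2, C4 and C6 and an acyl carbon on C1, which is the pattern of a benzoyl-capped 3,5,7-triketo acid folded by a Claisen condensation. Only O4 is an ether, so ring A can be unfolded to a 4-alkoxy-6-methyl-2-pyranone whose methyl carbon is C1.
- Retrosynthetic cuts, in order: O5'–Si; the bond from C1 of ring A to the benzoyl carbon together with the C1–C2 ring bond (giving a 4-alkoxy-6-methyl-2-pyranone and methyl benzoate); O4–C1' (Mitsunobu on triacetic acid lactone); C1'–C2' and C3'–CH3 (formaldehyde and methyl onto a terminal alkyne); C3'–C4' and C6'–C7' (acetylide and isopropenyl onto the two ends of epichlorohydrin).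
- Forward order: the side chain is built first and joined through O4 to the pyranone, a temporary ring. In one flask the benzoyl carbon, bringing ring B intact, is then bonded to the pyranone methyl carbon, the pyranone is opened and ring A is closed. Desilylation ends the route.
- Stereochemistry: C5' (S) comes from (S)-epichlorohydrin, whose C–O bond at the stereocentre is never broken. The 2'E alkene comes from syn methylalumination of the alkyne.

Key step: step 6

Remark: C5' is S by CIP analysis of the given SMILES; compounds 1, 2, 4, 10 and 12 and Mg(OMe)2 in MeOH are taken as commercial.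

**Step 1**
Reactants: 1 (S)-epichlorohydrin, (2S)-2-(chloromethyl)oxirane; 2 isopropenylmagnesium bromide, CH2=C(CH3)MgBr
Product: 3 (2S)-1-chloro-4-methylpent-4-en-2-ol
Conditions: 2 (1.3 equiv), CuI (10 mol %), THF, −40 → −20 °C; then aq. NH4Cl
Reagents that add atoms: none
Why: Copper-catalysed Grignard opening of the epoxide (SN2 at the unsubstituted ring carbon) should leave the C–Cl bond and the stereocentre untouched, so the S configuration of 1 is carried into 3.

**Step 2**
Reactants: 3 (2S)-1-chloro-4-methylpent-4-en-2-ol; 4 lithium acetylide–ethylenediamine complex, LiC≡CH·H2NCH2CH2NH2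
Product: 6 (4S)-2-methylhept-1-en-6-yn-4-ol, via epoxide 5 (not isolated)
Conditions: 4 (3 equiv), DMSO, 0 °C → rt; then H2O
Reagents that add atoms: none
Why: The acetylide should first act as base and close the chlorohydrin to epoxide 5 (intramolecular Williamson reaction, C–O bond at the stereocentre retained) and then open 5 at its terminal carbon (SN2 epoxide alkynylation), which places the S carbinol between the methallyl and propargyl arms.

**Step 3**
Reactants: 6 (4S)-2-methylhept-1-en-6-yn-4-ol
Product: 7 tert-butyl(dimethyl){[(4S)-2-methylhept-1-en-6-yn-4-yl]oxy}silane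
Conditions: TBSCl, imidazole, DMF, rt
Reagents that add atoms: tert-butyldimethylsilyl chloride (TBSCl), CC(C)(C)[Si](C)(C)Cl
Why: Imidazole-promoted silylation of a secondary alcohol is standard and masks the only O–H before the organoaluminium and amide-base steps.

**Step 4**
Reactants: 7 tert-butyl(dimethyl){[(4S)-2-methylhept-1-en-6-yn-4-yl]oxy}silane
Product: 9 (2E,5S)-5-{[tert-butyl(dimethyl)silyl]oxy}-3,7-dimethylocta-2,7-dien-1-ol, via alkenylalane 8 (not isolated)
Conditions: AlMe3 (2.5 equiv), Cp2ZrCl2 (0.3 equiv), CH2Cl2, 0 °C → rt; evaporate, hexane; n-BuLi, −78 → 0 °C; (CH2O)n, THF, rt; then cold 1 M HCl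
Reagents that add atoms: trimethylaluminium, C[Al](C)C; formaldehyde (as paraformaldehyde), C=O
Why: Negishi zirconium-catalysed methylalumination adds CH3 and Al syn across the terminal alkyne with Al on the terminal carbon, and the derived alanate should transfer the alkenyl group to formaldehyde with retention, which fixes the 2E trisubstituted alkene while the 1,1-disubstituted alkene and the silyl ether stay inert.

**Step 5**
Reactants: 9 (2E,5S)-5-{[tert-butyl(dimethyl)silyl]oxy}-3,7-dimethylocta-2,7-dien-1-ol; 10 4-hydroxy-6-methyl-2H-pyran-2-one (triacetic acid lactone)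
Product: 11 4-{[(2E,5S)-5-{[tert-butyl(dimethyl)silyl]oxy}-3,7-dimethylocta-2,7-dien-1-yl]oxy}-6-methyl-2H-pyran-2-one
Conditions: PPh3, DIAD, THF, 0 °C → rt
Reagents that add atoms: none
Why: In this Mitsunobu etherification the acidic vinylogous acid 10 should be alkylated on O4 by SN2 displacement of the primary allylic alkoxyphosphonium ion, with the secondary carbinol silylated and the E alkene untouched.

**Step 6**
Reactants: 11 4-{[(2E,5S)-5-{[tert-butyl(dimethyl)silyl]oxy}-3,7-dimethylocta-2,7-dien-1-yl]oxy}-6-methyl-2H-pyran-2-one; 12 methyl benzoate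
Product: 16 (4-{[(2E,5S)-5-{[tert-butyl(dimethyl)silyl]oxy}-3,7-dimethylocta-2,7-dien-1-yl]oxy}-2,6-dihydroxyphenyl)(phenyl)methanone, via lithiated pyranone 13 (not isolated), via phenacylpyranone 14 (not isolated), via diketo ester 15 (not isolated)
Conditions: LiN(SiMe3)2 (2.3 equiv), THF, −78 °C; 12 (1.1 equiv), −78 → 0 °C; then Mg(OMe)2 (3 equiv), MeOH, 65 °C; cold 0.5 M HCl to pH 4
Reagents that add atoms: none
Why: Proposed new method: LiN(SiMe3)2 should remove a proton from the 6-methyl group of 11, which is acidified through C5=C6 and C3=C4 by the lactone carbonyl, and carbanion 13 should add to methyl benzoate and expel methoxide (crossed Claisen acylation, the second equivalent of base storing 14 as its enolate), after which methoxide with Mg(OMe)2 opens the lactone at its carbonyl carbon to the magnesium chelate of 15, whose C6 (heptenoate numbering) attacks the ester carbon C1 and, after loss of methoxide and enolisation, gives ring A. The closest known reaction types are the stepwise C-acylation of lithiated 4-methoxy-6-methyl-2-pyranone with esters and the separate Mg(OMe)2-induced recyclisation of 6-(2-oxoalkyl)-4-methoxy-2-pyranones to 2-acyl-5-methoxyresorcinols, and the untested part is their merger in one flask on an allylic 4-alkoxy ether. Ring A closes by a 6-exo-trig Dieckmann-type (intramolecular Claisen) condensation that aromatisation makes irreversible. No stereocentre is formed, and C5' is remote from every anionic site and carries a silyl ether, so it should not be at risk. The step needs metalation at the methyl carbon and not at C3 (the extended enolate is the more stable one), C-acylation and not O-acylation (O-acylation by an ester is reversible), and Claisen and not aldol folding, which the magnesium 5,7-diketonate (C6 the only nucleophile, C7 carbonyl deactivated), the enol ether at C3 (C2 stays sp2 and unreactive) and the former ring double bond (ester held cis to C4) should secure. Retention of the O4 allylic ether against exchange with methoxide rests on the substrate being an electron-rich enolate or chelate throughout.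

**Step 7**
Reactants: 16 (4-{[(2E,5S)-5-{[tert-butyl(dimethyl)silyl]oxy}-3,7-dimethylocta-2,7-dien-1-yl]oxy}-2,6-dihydroxyphenyl)(phenyl)methanone
Product: 17 (2,6-dihydroxy-4-{[(2E,5S)-5-hydroxy-3,7-dimethylocta-2,7-dien-1-yl]oxy}phenyl)(phenyl)methanone
Conditions: Bu4NF (4 equiv), THF, 0 °C → rt; then aq. NH4Cl
Reagents that add atoms: none
Why: Fluoride should cleave the Si–O bond (standard silyl ether removal) without breaking the C5'–O bond, the aryl allyl ether or the alkenes, so the S configuration is retained in the target.

**Compound list**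

1 | (S)-epichlorohydrin, (2S)-2-(chloromethyl)oxirane | C1[C@H](O1)CCl | starting material
2 | isopropenylmagnesium bromide | C=C(C)[Mg]Br | starting material
3 | (2S)-1-chloro-4-methylpent-4-en-2-ol | C=C(C)C[C@H](O)CCl | intermediate
4 | lithium acetylide–ethylenediamine complex | [Li]C#C.NCCN | starting material
5 | (2S)-2-(2-methylprop-2-en-1-yl)oxirane | C=C(C)C[C@H]1CO1 | intermediate
6 | (4S)-2-methylhept-1-en-6-yn-4-ol | C=C(C)C[C@H](O)CC#C | intermediate
7 | tert-butyl(dimethyl){[(4S)-2-methylhept-1-en-6-yn-4-yl]oxy}silane | C=C(C)C[C@H](O[Si](C)(C)C(C)(C)C)CC#C | intermediate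
8 | [(1E,4S)-4-{[tert-butyl(dimethyl)silyl]oxy}-2,6-dimethylhepta-1,6-dien-1-yl](dimethyl)alane | C=C(C)C[C@H](O[Si](C)(C)C(C)(C)C)C/C(C)=C/[Al](C)C | intermediate
9 | (2E,5S)-5-{[tert-butyl(dimethyl)silyl]oxy}-3,7-dimethylocta-2,7-dien-1-ol | C=C(C)C[C@H](O[Si](C)(C)C(C)(C)C)C/C(C)=C/CO | intermediate
10 | 4-hydroxy-6-methyl-2H-pyran-2-one (triacetic acid lactone) | CC1=CC(O)=CC(=O)O1 | starting material
11 | 4-{[(2E,5S)-5-{[tert-butyl(dimethyl)silyl]oxy}-3,7-dimethylocta-2,7-dien-1-yl]oxy}-6-methyl-2H-pyran-2-one | C=C(C)C[C@H](O[Si](C)(C)C(C)(C)C)C/C(C)=C/COC1=CC(=O)OC(C)=C1 | intermediate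
12 | methyl benzoate | COC(=O)c1ccccc1 | starting material
13 | {[4-{[(2E,5S)-5-{[tert-butyl(dimethyl)silyl]oxy}-3,7-dimethylocta-2,7-dien-1-yl]oxy}-2-oxo-2H-pyran-6-yl]methyl}lithium | C=C(C)C[C@H](O[Si](C)(C)C(C)(C)C)C/C(C)=C/COC1=CC(=O)OC(C[Li])=C1 | intermediate
14 | 4-{[(2E,5S)-5-{[tert-butyl(dimethyl)silyl]oxy}-3,7-dimethylocta-2,7-dien-1-yl]oxy}-6-(2-oxo-2-phenylethyl)-2H-pyran-2-one | C=C(C)C[C@H](O[Si](C)(C)C(C)(C)C)C/C(C)=C/COC1=CC(=O)OC(CC(=O)c2ccccc2)=C1 | intermediate
15 | methyl (2E)-3-{[(2E,5S)-5-{[tert-butyl(dimethyl)silyl]oxy}-3,7-dimethylocta-2,7-dien-1-yl]oxy}-5,7-dioxo-7-phenylhept-2-enoate | C=C(C)C[C@H](O[Si](C)(C)C(C)(C)C)C/C(C)=C/CO/C(CC(=O)CC(=O)c1ccccc1)=C/C(=O)OC | intermediate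
16 | (4-{[(2E,5S)-5-{[tert-butyl(dimethyl)silyl]oxy}-3,7-dimethylocta-2,7-dien-1-yl]oxy}-2,6-dihydroxyphenyl)(phenyl)methanone | C=C(C)C[C@H](O[Si](C)(C)C(C)(C)C)C/C(C)=C/COc1cc(O)c(C(=O)c2ccccc2)c(O)c1 | intermediate
17 | (2,6-dihydroxy-4-{[(2E,5S)-5-hydroxy-3,7-dimethylocta-2,7-dien-1-yl]oxy}phenyl)(phenyl)methanone | C=C(C)C[C@H](O)C/C(C)=C/COc1cc(O)c(C(=O)c2ccccc2)c(O)c1 | target

Total step count: 7
Longest linear sequence: 7 steps (1 → 3 → 6 → 7 → 9 → 11 → 16 → 17)

**Steps most likely to fail**

Step 6 (new method). What may go wrong: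
- deprotonation at C3 of the pyranone in competition with the methyl group;
- proton transfer from phenacylpyranone 14 to unreacted carbanion, which stalls the acylation;
- exchange of the allylic O4 alkoxy group for methoxy by conjugate addition–elimination during the Mg(OMe)2 stage;
- folding of 15 in the aldol sense to a biaryl resorcylate.

The fallback uses known chemistry and makes ring A before the ether. It sets out from alcohol 9 and comes back at 16. Phloroglucinol is C-benzoylated (benzoyl chloride, AlCl3, nitrobenzene; Friedel–Crafts acylation) to (2,4,6-trihydroxyphenyl)(phenyl)methanone F1. Mitsunobu etherification of F1 with 9 (PPh3, DIAD, THF) should then take place at the 4-OH, because the 2-OH and 6-OH are hydrogen-bonded to the carbonyl, and should give 16.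

Step 4. What may go wrong:
- methylalumination with incomplete regiocontrol;
- protonolysis of the alkenyl–aluminium bond before hydroxymethylation;
- slow transfer of the alkenyl group from the alanate to polymeric formaldehyde.

The fallback builds the trisubstituted alkene by addition–elimination instead of carbometalation. It sets out from 7 and comes back at 9. The lithium acetylide of 7 is carboxylated (n-BuLi, ClCO2Me, THF, −78 °C) to methyl (5S)-5-{[tert-butyl(dimethyl)silyl]oxy}-7-methyloct-7-en-2-ynoate F2. Anti conjugate addition of benzenethiol (PhSH, catalytic NaOMe, MeOH) should give methyl (2Z,5S)-5-{[tert-butyl(dimethyl)silyl]oxy}-7-methyl-3-(phenylsulfanyl)octa-2,7-dienoate F3. Copper-mediated replacement of the sulfanyl group by methyl with retention (MeMgI, CuI, THF, −78 °C) should give methyl (2E,5S)-5-{[tert-butyl(dimethyl)silyl]oxy}-3,7-dimethylocta-2,7-dienoate F4. Reduction with (Me2CHCH2)2AlH in CH2Cl2 at −78 °C then gives 9.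

Step 5. What may go wrong:
- alkylation of the ambident pyranone anion at the carbonyl oxygen or at C3 instead of O4;
- allylic transposition (SN2′ attack) in the side chain.

The fallback reverses the polarity of the ether formation. It sets out from 10 and comes back at 11. Compound 10 is converted into 4-bromo-6-methyl-2H-pyran-2-one F5 (P2O5, Bu4NBr, toluene, 100 °C). The sodium alkoxide of 9 (NaH, THF, 0 °C) should then add at C4 and expel bromide (addition–elimination on the vinylogous acyl bromide) to give 11.

**Further compounds**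

F1 | step 6 | (2,4,6-trihydroxyphenyl)(phenyl)methanone | O=C(c1ccccc1)c1c(O)cc(O)cc1O
F2 | step 4 | methyl (5S)-5-{[tert-butyl(dimethyl)silyl]oxy}-7-methyloct-7-en-2-ynoate | C=C(C)C[C@H](O[Si](C)(C)C(C)(C)C)CC#CC(=O)OC
F3 | step 4 | methyl (2Z,5S)-5-{[tert-butyl(dimethyl)silyl]oxy}-7-methyl-3-(phenylsulfanyl)octa-2,7-dienoate | C=C(C)C[C@H](O[Si](C)(C)C(C)(C)C)C/C(Sc1ccccc1)=C/C(=O)OC
F4 | step 4 | methyl (2E,5S)-5-{[tert-butyl(dimethyl)silyl]oxy}-3,7-dimethylocta-2,7-dienoate | C=C(C)C[C@H](O[Si](C)(C)C(C)(C)C)C/C(C)=C/C(=O)OC
F5 | step 5 | 4-bromo-6-methyl-2H-pyran-2-one | CC1=CC(Br)=CC(=O)O1
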